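## Analysis of the target

Target 11 is 1-(2,6-dimethoxyphenyl)-9-(4-hydroxyphenyl)nonan-1-one: an unbranched nine-carbon chain whose C1 is a ketone carbon bonded to ring A (the 2,6-dimethoxyphenyl ring) and whose C9 is bonded to ring B para to a free phenolic hydroxyl. It has no stereocenter and no ring that must be built, because both benzene rings can be bought with their oxygen substituents in place; the task is to join pieces at the right atoms. The sensitive groups are the phenol O–H, the ketone and the enolisable C2 methylene beside it. The phenol is acidic and must stay distinguishable from the two aryl methyl ethers of ring A, so a methyl ether cannot serve as its mask. The difficulty sits at C1: the carbonyl lies between two ortho methoxy groups, a position that electrophilic acylation of a 1,3-dimethoxyarene avoids in favour of the carbon para to a methoxy group, and that is crowded enough to make attack of a carbon nucleophile on a 2,6-dimethoxybenzoyl derivative slow. The methylenes C3 to C9 carry no handle, so skeletal bonds are sensibly made only at the two chain ends. The plan rests on the fact that C1 carries an unbranched CH2–CH2 unit (C2–C3), which is what results when a formyl C–H bond adds across a terminal alkene with the acyl carbon going to the end carbon. Ring A, the ring A–C1 bond and the carbonyl oxidation level are then all contained in aldehyde 6, and C2 to C9 with ring B in terminal alkene 5.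

## Retrosynthetic reasoning

**Unmasking the phenol (11 back to 10).** The O–H of 11 is traced back to the O–Si bond of silyl ether 10. A mask is needed because ring B is joined to the chain through an aryl magnesium reagent. A tert-butyldimethylsilyl ether is chosen because fluoride removes it without touching the aryl methyl ethers or the ketone, and because it has neither an acidic hydrogen nor a donor that would hold rhodium in the step before.

**The C1–C2 bond (10 back to 5 and 6).** This is the only cut that leaves ring A with its carbonyl carbon attached, in the form of purchasable aldehyde 6. Cutting the ring A–C1 bond instead would call for acylation at the disfavoured ring position or substitution at a carbonyl buried between two methoxy groups, and no bond further along the chain has a functional handle. The cut gives two fragments of similar size, needs no change of oxidation level and puts every atom of both partners into the product. The forward reaction must add the formyl C–H of 6 across the C=C of 5 with the acyl carbon on the terminal carbon. A free acyl rhodium hydride would lose carbon monoxide, so the aldehyde is converted in the flask to aldimine 7 and then to pyridyl aldimine 8, whose ring nitrogen holds rhodium in a chelate. The coupled ketimine 9 is hydrolysed to 10 in the same operation.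

**The C9–ring B bond (5 back to 4 and 3).** This aryl–alkyl bond is cut so that the whole C2–C9 unit with its terminal alkene comes from bromide 3, which is sold with exactly this chain length. Building the chain stepwise would cost several steps for no gain. The forward reaction is a copper-catalysed alkylation of aryl Grignard reagent 4 by the primary bromide of 3; it must outrun homocoupling of 4 and leave the remote alkene alone.

**The aryl metal and the mask (4 back to 2 back to 1).** The C–Mg bond of 4 comes from the C–Br bond of 2, and the O–Si bond of 2 from the O–H of commodity phenol 1. Silylation comes first so that no acidic hydrogen is present when the Grignard reagent is made.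

## Alternatives that were turned down

**Alternative 1:** Ring A is taken apart at the bond between its ipso carbon (the one bearing C1) and an ortho carbon, leading back to the open-chain dioxo ester A1. In the forward direction a base would generate the diketonate of A1, and its central carbon would acylate itself on the ester carbon in a Claisen (Dieckmann-type) closure to give the 2-acylcyclohexane-1,3-dione A2. Ring A would then be dehydrogenated to the aromatic level, both new hydroxyls methylated and the benzyl ether removed.
- For it: the acyl group is placed between the two oxygens by construction, the hindered ketone is made intramolecularly, and only cheap base chemistry is used.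
- Against it: the 1,2,3-pattern of ring A is a catalogue item in 6, so building the ring solves a problem the target does not pose. A1 needs several C–C bond formations of its own. O-acylation and retro-Claisen cleavage compete with the closure. The later double O-methylation is sluggish because each new hydroxyl is hydrogen bonded to the C1 carbonyl. The hydrogenolysis must spare the aryl ketone.
- Comparison: it is stronger in one respect, since it needs no precious metal and does not depend on a catalyst accepting a doubly ortho-substituted aldehyde. The chosen strategy offers in its place ring A bought complete, one redox-neutral bond formation, and four steps against well over twice that number.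

**Alternative 2:** Ring B is cut at its ipso–ortho bond and at the ortho–meta bond on the other side, leading back to keto aldehyde A3 and methyl vinyl ketone A4. In the forward direction a secondary-amine enamine of A3 would add to A4, and the methyl ketone would then condense on the former aldehyde carbon (a Robinson-type annulation of an aldehyde) to give the racemic cyclohexenone A5. Dehydrogenation of A5 would give 11 directly.
- For it: the phenol appears only in the last step, so no protecting group is needed, and the key step is metal-free.
- Against it: A3 already contains the hindered aryl ketone, so the real difficulty of the target is only moved into the preparation of A3, an eleven-carbon chain with different carbonyl groups at its two ends. A stereocenter is made only to be destroyed. The final oxidation has to aromatize ring B in the presence of the electron-rich ring A and of a second enolisable ketone, both open to halogenation or over-oxidation.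
- Comparison: on protecting-group economy this alternative is stronger, and the chosen route does spend two steps on putting on and taking off a silyl group. In return the chosen route buys ring B as a phenol, needs no oxidation, and makes in its key step exactly the C1–C2 bond that A3 would still have to acquire.

**Alternative 3:** The target ketone is traced back to the tertiary cyclononanol A6, in which C1 and C9 are joined in a nine-membered ring, and to 4-bromophenyl acetate A7. In the forward direction the O–H of A6 would be oxidized to an alkoxy radical, β-scission of the ring C1–C9 bond would give the aryl ketone and a primary radical at C9, and a nickel catalyst would join C9 to the brominated carbon of A7 to give acetate A8. Cleavage of the acetate would give 11.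
- For it: the hindered ketone is unveiled and not built, the ring A–C1 bond comes from an easy aryllithium addition to cyclononanone A9, and the sequence has only three steps.
- Against it: A9 is a costly medium-ring ketone. β-Scission of an unstrained ring has less driving force than the strained cases and is reversible. The primary C9 radical on a flexible chain can shift by 1,5-hydrogen transfer or be reduced before nickel captures it, which would move or lose the arylation site. The electron-rich ring A is itself open to oxidation under the conditions that generate the alkoxy radical. Merging ring opening with nickel arylation on an unstrained, hindered carbinol would stretch the known scope.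
- Comparison: in step count this alternative is equal or slightly better. The chosen strategy offers commodity starting materials, a closed-shell organometallic pathway in which the position of the new bond is fixed by the alkene terminus, complete atom economy in the key step, and a key reaction that is known for this substrate class.

Key step: step 3

## Route

Step 1
Reactants: 1 4-bromophenol
Product: 2 (4-bromophenoxy)(tert-butyl)dimethylsilane
Conditions: TBSCl (1.1 equiv), imidazole (2 equiv), DMF, rt
Reagents that add atoms: tert-butyldimethylsilyl chloride (TBSCl), CC(C)(C)[Si](C)(C)Cl
Why: Imidazole-promoted O-silylation of a phenol; it removes the acidic hydrogen before the Grignard step and gives a mask that can later be taken off without touching aryl methyl ethers.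

Step 2
Reactants: 2 (4-bromophenoxy)(tert-butyl)dimethylsilane (1.3 equiv), 3 8-bromooct-1-ene (1.0 equiv)
Product: 5 tert-butyldimethyl[4-(oct-7-en-1-yl)phenoxy]silane, via aryl Grignard reagent 4 (not isolated)
Conditions: Mg (I2 cat.), THF, 50 °C; then 3, Li2CuCl4 (3 mol %), THF, −10 °C to rt
Reagents that add atoms: none
Why: Magnesium inserts into the aryl C–Br bond to give 4, to which the aryl silyl ether is inert; Li2CuCl4 is reduced by 4 to an aryl cuprate of monovalent copper that displaces the primary bromide of 3 (copper-catalysed Grignard alkylation, Kochi coupling). The isolated terminal alkene is a spectator.

Step 3
Reactants: 5 tert-butyldimethyl[4-(oct-7-en-1-yl)phenoxy]silane (1.5 equiv), 6 2,6-dimethoxybenzaldehyde (1.0 equiv)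
Product: 10 9-[4-(tert-butyldimethylsilyloxy)phenyl]-1-(2,6-dimethoxyphenyl)nonan-1-one, via N-phenyl aldimine 7 (not isolated), via pyridyl aldimine 8 (not isolated), via pyridyl ketimine 9 (not isolated)
Conditions: RhCl(PPh3)3 (5 mol %), 2-amino-3-picoline (40 mol %), PhNH2 (60 mol %), PhCO2H (10 mol %), toluene, 130 °C, sealed tube; then 1 M HCl (aq), THF, rt
Reagents that add atoms: none
Why: Chelation-assisted intermolecular hydroacylation, a known rhodium-catalysed coupling of aromatic aldehydes with 1-alkenes through a transient 2-aminopyridyl aldimine. Aldehyde 6 condenses with aniline to 7, which exchanges its amine for 2-amino-3-picoline to give 8; the pyridine nitrogen of 8 guides RhCl(PPh3)3 (monovalent rhodium) into the imine C–H bond and holds the resulting iminoacyl hydride of trivalent rhodium in a five-membered chelate that has no carbonyl group to extrude, so decarbonylation is shut off. The terminal C=C of 5 then inserts into the Rh–H bond with the metal on the unsubstituted end carbon, and reductive elimination joins that carbon (C2 of the target) to the iminoacyl carbon (C1), returning monovalent rhodium and ketimine 9. Water set free in the condensation, with benzoic acid as proton shuttle, hydrolyses 9 to ketone 10 and releases the picoline for the next turnover; the dilute acid wash completes the hydrolysis of what remains. No ring is closed and no stereocenter is created. The selectivity required is linear over branched addition, which the monosubstituted alkene secures because the crowded chelated metal avoids a secondary alkyl, and coupling faster than migration of the double bond, which the excess of 5 covers. Ring A helps in two ways: both positions ortho to C1 carry methoxy groups, so the ortho C–H alkylation that a ketimine such as 9 can otherwise undergo with excess alkene is impossible, and the hindered acyl carbon is never attacked by a nucleophile because its bond to ring A is already present in 6. The aryl silyl ether carries no acidic hydrogen and should pass unchanged, and any portion that is lost would simply appear as target 11.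

Step 4
Reactants: 10 9-[4-(tert-butyldimethylsilyloxy)phenyl]-1-(2,6-dimethoxyphenyl)nonan-1-one
Product: 11 1-(2,6-dimethoxyphenyl)-9-(4-hydroxyphenyl)nonan-1-one
Conditions: TBAF (1.1 equiv), AcOH (1.1 equiv), THF, 0 °C to rt
Reagents that add atoms: none
Why: Fluoride-induced desilylation driven by the strong Si–F bond; the acetic acid protonates the phenoxide as it forms, which keeps the enolisable ketone away from basic fluoride. Aryl methyl ethers and the ketone do not react.

## Compound list

1 | 4-bromophenol | Oc1ccc(Br)cc1 | starting material
2 | (4-bromophenoxy)(tert-butyl)dimethylsilane | CC(C)(C)[Si](C)(C)Oc1ccc(Br)cc1 | intermediate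
3 | 8-bromooct-1-ene | C=CCCCCCCBr | starting material
4 | [4-(tert-butyldimethylsilyloxy)phenyl]magnesium bromide | CC(C)(C)[Si](C)(C)Oc1ccc([Mg]Br)cc1 | intermediate
5 | tert-butyldimethyl[4-(oct-7-en-1-yl)phenoxy]silane | C=CCCCCCCc1ccc(O[Si](C)(C)C(C)(C)C)cc1 | intermediate
6 | 2,6-dimethoxybenzaldehyde | COc1cccc(OC)c1C=O | starting material
7 | (E)-1-(2,6-dimethoxyphenyl)-N-phenylmethanimine | COc1cccc(OC)c1/C=N/c1ccccc1 | intermediate
8 | (E)-1-(2,6-dimethoxyphenyl)-N-(3-methylpyridin-2-yl)methanimine | COc1cccc(OC)c1/C=N/c1ncccc1C | intermediate
9 | 9-[4-(tert-butyldimethylsilyloxy)phenyl]-1-(2,6-dimethoxyphenyl)-N-(3-methylpyridin-2-yl)nonan-1-imine (C=N geometry not fixed) | COc1cccc(OC)c1C(CCCCCCCCc1ccc(O[Si](C)(C)C(C)(C)C)cc1)=Nc1ncccc1C | intermediate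
10 | 9-[4-(tert-butyldimethylsilyloxy)phenyl]-1-(2,6-dimethoxyphenyl)nonan-1-one | COc1cccc(OC)c1C(=O)CCCCCCCCc1ccc(O[Si](C)(C)C(C)(C)C)cc1 | intermediate
11 | 1-(2,6-dimethoxyphenyl)-9-(4-hydroxyphenyl)nonan-1-one | COc1cccc(OC)c1C(=O)CCCCCCCCc1ccc(O)cc1 | target

## Step count and least certain steps

Total step count: 4. Longest linear sequence: 4 steps (1 to 2 to 5 to 10 to 11); 3 and 6 are bought and enter in steps 2 and 3.

**Step 3 (key step).**
- What may go wrong: the formyl group of 6 lies between two methoxy groups, so condensation to 7 and 8 and the C–H insertion may be slow. That would give the rhodium hydride time to move the double bond of 5 into the chain, and the internal isomers couple more slowly and are lost to the product. An ortho methoxy oxygen may also bind rhodium after insertion and retard reductive elimination. Partial loss of the silyl group under hot amine and acid is possible but harmless.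
- Fallback: the same C1–C2 bond is made by polar chemistry, setting out from 5 (with 6) and coming back at 10. Hydroboration of 5 with 9-BBN in THF and oxidation with NaBO3·4H2O (mild enough for the aryl silyl ether) should give 8-[4-(tert-butyldimethylsilyloxy)phenyl]octan-1-ol F1. An Appel reaction (CBr4, PPh3, CH2Cl2) converts it to [4-(8-bromooctyl)phenoxy](tert-butyl)dimethylsilane F2. Magnesium insertion in THF gives {8-[4-(tert-butyldimethylsilyloxy)phenyl]octyl}magnesium bromide F3, which adds to the formyl group of 6 to give, after NH4Cl work-up, racemic 9-[4-(tert-butyldimethylsilyloxy)phenyl]-1-(2,6-dimethoxyphenyl)nonan-1-ol F4. Dess–Martin oxidation of F4 returns to 10. An aldehyde is far more open to a Grignard reagent than a 2,6-dimethoxybenzoyl derivative, so this detour also avoids the hindered acyl substitution, at the price of four more operations.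

**Step 2.**
- What may go wrong: oxidative homocoupling of 4 when the copper salt is reduced, and substitution at the unactivated primary bromide too slow to consume 4 before it is quenched; halogen–magnesium exchange between 4 and 3 would add Wurtz-type by-products.
- Fallback: the polarity is reversed, setting out from 3 and 2 and coming back at 5 without passing through 4. Zinc dust with LiCl in THF at 50 °C inserts into 3 to give oct-7-en-1-ylzinc bromide F5, which is joined to aryl bromide 2 in a Negishi coupling with Pd(OAc)2 and SPhos (zerovalent palladium formed in the flask) in THF at rt.

**Step 4.**
- What may go wrong: this is the safest step; the remaining concerns are base-induced self-condensation at the enolisable C2 methylene if the buffering is insufficient, and loss of material in separating the polar phenol from tetrabutylammonium salts.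
- Fallback: the order of events is changed, setting out from 5 and coming back at 11. The silyl ether is cleaved before the key step with K2CO3 in MeOH at rt to give 4-(oct-7-en-1-yl)phenol F6, and F6 is then coupled with 6 under the conditions of step 3 to give 11 directly. The catalyst system already operates in the presence of benzoic acid, aniline and water, so a phenol O–H is not expected to stop it, and the ketone is then never exposed to fluoride.

## Further compounds

F1 | step 3 | 8-[4-(tert-butyldimethylsilyloxy)phenyl]octan-1-ol | OCCCCCCCCc1ccc(O[Si](C)(C)C(C)(C)C)cc1
F2 | step 3 | [4-(8-bromooctyl)phenoxy](tert-butyl)dimethylsilane | BrCCCCCCCCc1ccc(O[Si](C)(C)C(C)(C)C)cc1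
F3 | step 3 | {8-[4-(tert-butyldimethylsilyloxy)phenyl]octyl}magnesium bromide | Br[Mg]CCCCCCCCc1ccc(O[Si](C)(C)C(C)(C)C)cc1
F4 | step 3 | racemic 9-[4-(tert-butyldimethylsilyloxy)phenyl]-1-(2,6-dimethoxyphenyl)nonan-1-ol | COc1cccc(OC)c1C(O)CCCCCCCCc1ccc(O[Si](C)(C)C(C)(C)C)cc1
F5 | step 2 | oct-7-en-1-ylzinc bromide | C=CCCCCCC[Zn]Br
F6 | step 4 | 4-(oct-7-en-1-yl)phenol | C=CCCCCCCc1ccc(O)cc1
A1 | alternative 1 | methyl 15-[4-(benzyloxy)phenyl]-5,7-dioxopentadecanoate | COC(=O)CCCC(=O)CC(=O)CCCCCCCCc1ccc(OCc2ccccc2)cc1
A2 | alternative 1 | 2-[9-(4-benzyloxyphenyl)nonanoyl]cyclohexane-1,3-dione | O=C1CCCC(=O)C1C(=O)CCCCCCCCc1ccc(OCc2ccccc2)cc1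
A3 | alternative 2 | 11-(2,6-dimethoxyphenyl)-11-oxoundecanal | O=CCCCCCCCCCC(=O)c1c(OC)cccc1OC
A4 | alternative 2 | but-3-en-2-one (methyl vinyl ketone) | C=CC(C)=O
A5 | alternative 2 | racemic 4-[9-(2,6-dimethoxyphenyl)-9-oxononyl]cyclohex-2-en-1-one | O=C1C=CC(CCCCCCCCC(=O)c2c(OC)cccc2OC)CC1
A6 | alternative 3 | 1-(2,6-dimethoxyphenyl)cyclononan-1-ol | COc1cccc(OC)c1C1(O)CCCCCCCC1
A7 | alternative 3 | 4-bromophenyl acetate | CC(=O)Oc1ccc(Br)cc1
A8 | alternative 3 | 4-[9-(2,6-dimethoxyphenyl)-9-oxononyl]phenyl acetate | COc1cccc(OC)c1C(=O)CCCCCCCCc1ccc(OC(C)=O)cc1
A9 | alternative 3 | cyclononanone | O=C1CCCCCCCC1
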